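**Retrosynthetic overview**
- The free C17 acid comes from its tert-butyl ester by acidolysis in the last step.
- Rings A and B come from one head-to-tail bicyclisation of a fully oxidised acyclic tetraene. H adds at C3 of the terminal isopropylidene, C4–C5 and then C10–C9 close, and H is lost from C7. This is a one-electron copy of the labdane cyclase sequence.
- The single C6 acyloxy stereocentre of the acyclic precursor controls C5, C10 and C9. The Z-enoate geometry places the side chain equatorial at C9.
- The acyclic precursor comes from a Z-selective Horner–Wadsworth–Emmons reaction (C8=C9) between a C6-acyloxy phosphonate and a butenolide aldehyde. The phosphonate is built from a geranate-derived chloromethyl ketone and a phosphonoacetate, followed by CBS reduction and esterification.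
- Ring order: the butenolide is bought intact in 3-bromofuranone, then ring A and ring B form in the same flask.

Assumption: methyl (E)-geranate, (R)-2-methylbutanoic acid and 3-bromofuran-2(5H)-one are bought as catalogue single isomers, and labdane numbering (C1–C20) is used for positions.

**Step 1**
Reactants: 1 diphenyl phosphite; 2 tert-butyl bromoacetate
Product: 3 tert-butyl 2-(diphenoxyphosphoryl)acetate
Conditions: Et3N (1.2 equiv), CH2Cl2, 0 °C to rt
Reagents that add atoms: none
Why: Michaelis–Becker P-alkylation, in which the amine-generated phosphite anion displaces the activated primary bromide by SN2; no stereocentre is formed.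

**Step 2**
Reactants: 4 methyl (2E)-3,7-dimethylocta-2,6-dienoate (methyl geranate)
Product: 6 (3E)-1-chloro-4,8-dimethylnona-3,7-dien-2-one, via lithium hemiketal alkoxide 5 (not isolated)
Conditions: ICH2Cl (1.5 equiv), MeLi·LiBr (1.4 equiv, slow addition), THF–Et2O, −78 °C; then AcOH, −78 °C
Reagents that add atoms: chloroiodomethane ClCI
Why: Halomethyllithium carbenoid acylation of an ester, in which chloromethyllithium from I/Li exchange adds 1,2 and the tetrahedral alkoxide survives at −78 °C until the acidic quench, so only the chloromethyl ketone forms and the E-alkene is untouched.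

**Step 3**
Reactants: 3 tert-butyl 2-(diphenoxyphosphoryl)acetate; 6 (3E)-1-chloro-4,8-dimethylnona-3,7-dien-2-one
Product: 8 tert-butyl (5E)-2-(diphenoxyphosphoryl)-6,10-dimethyl-4-oxoundeca-5,9-dienoate (C2 epimers), via sodium phosphonate carbanion 7 (not isolated)
Conditions: NaH (1.1 equiv), THF, 0 °C; then 6, NaI (10 mol %), 0 °C to rt
Reagents that add atoms: none
Why: Malonate-type SN2 alkylation of a stabilised carbanion with an activated α-chloroketone forms C7–C8, the β,β-disubstituted enone resists Michael addition, and the new C2 centre is erased in step 7.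

**Step 4**
Reactants: 8 tert-butyl (5E)-2-(diphenoxyphosphoryl)-6,10-dimethyl-4-oxoundeca-5,9-dienoate
Product: 10 tert-butyl (4S,5E)-2-(diphenoxyphosphoryl)-4-hydroxy-6,10-dimethylundeca-5,9-dienoate (C2 epimers), via catecholborate ester 9 (not isolated)
Conditions: (R)-2-methyl-CBS-oxazaborolidine (15 mol %), catecholborane (1.8 equiv), toluene, −78 °C; then MeOH, pH 7 buffer
Reagents that add atoms: none
Why: Corey–Bakshi–Shibata reduction of an enone, in which the trisubstituted alkenyl arm is the large group and the CH2 arm the small one, so the (R)-catalyst gives the (S)-carbinol (labdane C6) by 1,2-hydride delivery only.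

**Step 5**
Reactants: 10 tert-butyl (4S,5E)-2-(diphenoxyphosphoryl)-4-hydroxy-6,10-dimethylundeca-5,9-dienoate; 11 (2R)-2-methylbutanoic acid
Product: 13 tert-butyl (4S,5E)-2-(diphenoxyphosphoryl)-6,10-dimethyl-4-{[(2R)-2-methylbutanoyl]oxy}undeca-5,9-dienoate (C2 epimers), via O-acylisourea 12 (not isolated)
Conditions: DCC (1.3 equiv), DMAP (10 mol %), CH2Cl2, 0 °C to rt
Reagents that add atoms: none
Why: Steglich esterification forms only the acyl C–O bond, so both the carbinol centre and the α-centre of the acid are retained, and the near-neutral medium avoids attack of the γ-oxygen on phosphorus.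

**Step 6**
Reactants: 14 3-bromofuran-2(5H)-one; 15 prop-2-en-1-ol (allyl alcohol)
Product: 16 3-(2-oxo-2,5-dihydrofuran-3-yl)propanal
Conditions: Pd(OAc)2 (5 mol %), Bu4NCl (1 equiv), NaHCO3 (2.5 equiv), DMF, 40 °C
Reagents that add atoms: none
Why: Mizoroki–Heck reaction under Jeffery conditions, in which the alkenylpalladium adds to the terminal carbon of allyl alcohol and β-hydride elimination toward the carbinol carbon releases the aldehyde; no stereocentre is formed.

**Step 7**
Reactants: 13 tert-butyl (4S,5E)-2-(diphenoxyphosphoryl)-6,10-dimethyl-4-{[(2R)-2-methylbutanoyl]oxy}undeca-5,9-dienoate; 16 3-(2-oxo-2,5-dihydrofuran-3-yl)propanal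
Product: 18 tert-butyl (2Z)-2-[(2S,3E)-4,8-dimethyl-2-{[(2R)-2-methylbutanoyl]oxy}nona-3,7-dien-1-yl]-5-(2-oxo-2,5-dihydrofuran-3-yl)pent-2-enoate, via sodium phosphonate carbanion 17 (not isolated)
Conditions: NaH (1.05 equiv), THF, 0 °C; then 16, −78 °C to 0 °C
Reagents that add atoms: none
Why: Ando-type Z-selective Horner–Wadsworth–Emmons olefination, in which the electron-poor diaryl phosphonate makes elimination fast and kinetic, so the C11 chain ends cis to the ester (farnesyl-type geometry, C7 trans to C11), and the fully consumed base leaves the butenolide and both stereocentres alone.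

**Step 8**
Reactants: 18 tert-butyl (2Z)-2-[(2S,3E)-4,8-dimethyl-2-{[(2R)-2-methylbutanoyl]oxy}nona-3,7-dien-1-yl]-5-(2-oxo-2,5-dihydrofuran-3-yl)pent-2-enoate
Product: 22 tert-butyl (5S,6S,9R,10R)-6-{[(2R)-2-methylbutanoyl]oxy}-16-oxo-15,16-epoxylabda-7,13-dien-17-oate, via acyclic C4 radical 19 (not isolated), via monocyclic C10 radical 20 (not isolated), via bicyclic C8 radical 21 (not isolated)
Conditions: [N,N'-bis(3,5-di-tert-butylsalicylidene)-1,2-cyclohexanediaminato]cobalt chloride, CoCl(C36H52N2O2) (10 mol %), PhSiH3 (30 mol % in three portions), degassed benzene (0.01 M), 50 °C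
Reagents that add atoms: none
Why: Proposed new method: the trivalent cobalt hydride made from the chloride and PhSiH3 transfers H• to C3 of the least hindered, most electron-rich alkene (the microscopic reverse of the known 1,1-disubstituted-to-trisubstituted alkene isomerisation) to give tertiary radical 19; 19 closes ring A 6-endo at C5 anti to the C7 chain of the A(1,3)-locked (S)-C6 centre (sets 5S); the nucleophilic radical 20 closes ring B 6-endo at the polarity-matched β-carbon C9 of the Z-enoate through a chair with the 6-acyloxy group and the C11 chain equatorial and the C10 methyl axial (sets 10R and 9R, trans-decalin); divalent cobalt then abstracts the less hindered C7–H of the tertiary α-ester radical 21 to give the conjugated 7-ene and return the hydride, so the step is a redox-neutral isomerisation; the closest known reaction types are cobalt-salen/silane MHAT cycloisomerisation of dienes, MHAT-initiated radical bicyclisation of oxygenated polyenes, and catalytic chain transfer (H abstraction from methacrylate-type radicals by divalent cobalt).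

**Step 9**
Reactants: 22 tert-butyl (5S,6S,9R,10R)-6-{[(2R)-2-methylbutanoyl]oxy}-16-oxo-15,16-epoxylabda-7,13-dien-17-oate
Product: 23 (5S,6S,9R,10R)-6-{[(2R)-2-methylbutanoyl]oxy}-16-oxo-15,16-epoxylabda-7,13-dien-17-oic acid (CNP0150853.1)
Conditions: CF3CO2H–CH2Cl2 (1:4), 0 °C to rt
Reagents that add atoms: none
Why: E1 acidolysis of the tert-butyl ester, in which the secondary ester, the butenolide and the C6–O bond (allylic only to an electron-poor alkene, so it does not ionise) survive and no stereocentre is touched.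

**Compound list**

| No. | Name | SMILES | Role |
|---|---|---|---|
| 1 | diphenyl phosphite | O=[PH](Oc1ccccc1)Oc1ccccc1 | starting material |
| 2 | tert-butyl bromoacetate | CC(C)(C)OC(=O)CBr | starting material |
| 3 | tert-butyl 2-(diphenoxyphosphoryl)acetate | CC(C)(C)OC(=O)CP(=O)(Oc1ccccc1)Oc1ccccc1 | intermediate |
| 4 | methyl (2E)-3,7-dimethylocta-2,6-dienoate | COC(=O)/C=C(\C)CCC=C(C)C | starting material |
| 5 | lithium (3E)-1-chloro-2-methoxy-4,8-dimethylnona-3,7-dien-2-olate | [Li+].[O-]C(CCl)(OC)/C=C(\C)CCC=C(C)C | intermediate |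
| 6 | (3E)-1-chloro-4,8-dimethylnona-3,7-dien-2-one | ClCC(=O)/C=C(\C)CCC=C(C)C | intermediate |
| 7 | sodium salt of 3 (phosphonate carbanion) | [Na+].CC(C)(C)OC(=O)[CH-]P(=O)(Oc1ccccc1)Oc1ccccc1 | intermediate |
| 8 | tert-butyl (5E)-2-(diphenoxyphosphoryl)-6,10-dimethyl-4-oxoundeca-5,9-dienoate, C2 epimers | CC(C)(C)OC(=O)C(CC(=O)/C=C(\C)CCC=C(C)C)P(=O)(Oc1ccccc1)Oc1ccccc1 | intermediate |
| 9 | catecholborate ester of 10 | CC(C)(C)OC(=O)C(C[C@H](OB1Oc2ccccc2O1)/C=C(\C)CCC=C(C)C)P(=O)(Oc1ccccc1)Oc1ccccc1 | intermediate |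
| 10 | tert-butyl (4S,5E)-2-(diphenoxyphosphoryl)-4-hydroxy-6,10-dimethylundeca-5,9-dienoate, C2 epimers | CC(C)(C)OC(=O)C(C[C@H](O)/C=C(\C)CCC=C(C)C)P(=O)(Oc1ccccc1)Oc1ccccc1 | intermediate |
| 11 | (2R)-2-methylbutanoic acid | CC[C@@H](C)C(=O)O | starting material |
| 12 | O-[(2R)-2-methylbutanoyl]-N,N'-dicyclohexylisourea | CC[C@@H](C)C(=O)OC(=NC1CCCCC1)NC1CCCCC1 | intermediate |
| 13 | tert-butyl (4S,5E)-2-(diphenoxyphosphoryl)-6,10-dimethyl-4-{[(2R)-2-methylbutanoyl]oxy}undeca-5,9-dienoate, C2 epimers | CC[C@@H](C)C(=O)O[C@H](/C=C(\C)CCC=C(C)C)CC(C(=O)OC(C)(C)C)P(=O)(Oc1ccccc1)Oc1ccccc1 | intermediate |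
| 14 | 3-bromofuran-2(5H)-one | O=C1OCC=C1Br | starting material |
| 15 | prop-2-en-1-ol | C=CCO | starting material |
| 16 | 3-(2-oxo-2,5-dihydrofuran-3-yl)propanal | O=CCCC1=CCOC1=O | intermediate |
| 17 | sodium salt of 13 (phosphonate carbanion) | [Na+].CC[C@@H](C)C(=O)O[C@H](/C=C(\C)CCC=C(C)C)C[C-](C(=O)OC(C)(C)C)P(=O)(Oc1ccccc1)Oc1ccccc1 | intermediate |
| 18 | tert-butyl (2Z)-2-[(2S,3E)-4,8-dimethyl-2-{[(2R)-2-methylbutanoyl]oxy}nona-3,7-dien-1-yl]-5-(2-oxo-2,5-dihydrofuran-3-yl)pent-2-enoate | CC[C@@H](C)C(=O)O[C@H](/C=C(\C)CCC=C(C)C)C/C(C(=O)OC(C)(C)C)=C/CCC1=CCOC1=O | intermediate |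
| 19 | acyclic tertiary C4 radical (H added at C3 of 18) | CC[C@@H](C)C(=O)O[C@H](/C=C(\C)CCC[C](C)C)C/C(C(=O)OC(C)(C)C)=C/CCC1=CCOC1=O | intermediate |
| 20 | monocyclic tertiary C10 radical (ring A closed, 5R) | CC[C@@H](C)C(=O)O[C@H]([C@@H]1[C](C)CCCC1(C)C)C/C(C(=O)OC(C)(C)C)=C/CCC1=CCOC1=O | intermediate |
| 21 | bicyclic tertiary α-ester C8 radical (rings A and B closed) | CC[C@@H](C)C(=O)O[C@H]1C[C](C(=O)OC(C)(C)C)[C@H](CCC2=CCOC2=O)[C@@]2(C)CCCC(C)(C)[C@H]12 | intermediate |
| 22 | tert-butyl (5S,6S,9R,10R)-6-{[(2R)-2-methylbutanoyl]oxy}-16-oxo-15,16-epoxylabda-7,13-dien-17-oate (trans-decalin, 6α-acyloxy, 9β side chain) | CC[C@@H](C)C(=O)O[C@H]1C=C(C(=O)OC(C)(C)C)[C@H](CCC2=CCOC2=O)[C@@]2(C)CCCC(C)(C)[C@H]12 | intermediate |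
| 23 | (5S,6S,9R,10R)-6-{[(2R)-2-methylbutanoyl]oxy}-16-oxo-15,16-epoxylabda-7,13-dien-17-oic acid | CC[C@@H](C)C(=O)O[C@H]1C=C(C(=O)O)[C@H](CCC2=CCOC2=O)[C@@]2(C)CCCC(C)(C)[C@H]12 | target |

**Step count**
Total steps: 9. Longest linear sequence: 7 (steps 2, 3, 4, 5, 7, 8, 9).

**The three steps most likely to fail**

Step 8 (bicyclisation) carries four risks:
- H-atom transfer to the prenyl end may be slow.
- H-atom transfer to the enoate may compete and scramble its geometry.
- Face selectivity at C5 may be imperfect.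
- H abstraction at C9 instead of C7 would give the 8(9)-ene.

The fallback sets out from 18 and comes back at 22. The cascade is run as a group-transfer reaction instead of an isomerisation. With the same cobalt complex, stoichiometric PhSiH3 and slowly added S-phenyl benzenethiosulfonate, radical 21 is captured as the C8 phenyl sulfide F1. One equivalent of mCPBA at −78 °C gives the sulfoxide F2. Warming F2 in toluene over CaCO3 causes syn-elimination toward the less hindered C7–H and delivers 22.

Step 7 (Z-olefination) carries two risks. Z-selectivity may erode with the bulky α-substituent, and aldehyde 16 is sensitive to base. The fallback sets out from 13 (together with 14) and comes back at 18. Phosphonate 13 is olefinated with acrolein instead, giving the Z-dienoate F3. 9-BBN hydroborates only the terminal vinyl group to give the B-alkyl borane F4. A B-alkyl Suzuki coupling with 14 [PdCl2(dppf), K3PO4, DMF–H2O, rt] forms the C12–C13 bond and gives 18. This path does not need aldehyde 16 at all.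

Step 6 (Heck reaction) carries one main risk. β-Hydride elimination toward the ring side would give a dienol instead of the aldehyde. The fallback sets out from 14 and comes back at 16. Acrolein diethyl acetal is hydroborated with 9-BBN to the borane F5. B-alkyl Suzuki coupling of F5 with 14 [PdCl2(dppf), K3PO4, DMF–H2O] gives the acetal F6. Mild aqueous acid (PPTS, acetone–H2O) then releases 16.

**Further compounds**
F1 | step 8 | tert-butyl (5S,6S,9R,10S)-6-{[(2R)-2-methylbutanoyl]oxy}-16-oxo-8-(phenylsulfanyl)-15,16-epoxylabd-13-en-17-oate (C8 epimers) | CC[C@@H](C)C(=O)O[C@H]1CC(Sc2ccccc2)(C(=O)OC(C)(C)C)[C@H](CCC2=CCOC2=O)[C@@]2(C)CCCC(C)(C)[C@H]12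
F2 | step 8 | the corresponding C8 phenyl sulfoxide | CC[C@@H](C)C(=O)O[C@H]1CC(S(=O)c2ccccc2)(C(=O)OC(C)(C)C)[C@H](CCC2=CCOC2=O)[C@@]2(C)CCCC(C)(C)[C@H]12
F3 | step 7 | tert-butyl (2Z)-2-[(2S,3E)-4,8-dimethyl-2-{[(2R)-2-methylbutanoyl]oxy}nona-3,7-dien-1-yl]penta-2,4-dienoate | CC[C@@H](C)C(=O)O[C@H](/C=C(\C)CCC=C(C)C)C/C(C(=O)OC(C)(C)C)=C/C=C
F4 | step 7 | 9-BBN adduct of F3 (boron on the terminal carbon, C12) | CC[C@@H](C)C(=O)O[C@H](/C=C(\C)CCC=C(C)C)C/C(C(=O)OC(C)(C)C)=C/CCB1C2CCCC1CCC2
F5 | step 6 | 9-(3,3-diethoxypropyl)-9-borabicyclo[3.3.1]nonane | CCOC(CCB1C2CCCC1CCC2)OCC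
F6 | step 6 | 3-(3,3-diethoxypropyl)furan-2(5H)-one | CCOC(CCC1=CCOC1=O)OCC
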